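**Retrosynthetic overview**
1. The indole ring is made last: 22 comes from 2-iodoaniline and the side-chain aldehyde by Pd annulation. The aldehyde is carried as a dimethyl acetal from step 1.
2. CO2H and C=CMe2 are revealed together: acid 18 comes from the tertiary allylic δ-lactone 16 by Pd–H opening, and 16 from keto ester 13 plus isopropenyl-MgBr.
3. Key step: 13 comes from cyclopentanone 6, CH2Br2 and methyl acrylate. A 1,2-shift of the quaternary carbon onto a carbenoid carbon expands the ring from five to six members, and the resulting enolate is captured by acrylate.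
4. 6 comes from enone 4 by catalytic asymmetric Me addition and MeI trapping. 4 comes from 1 and 2 by B-alkyl Suzuki coupling.
5. Ring order: cyclopentane (bought), then cyclohexane (ring expansion), then transient δ-lactone, then the pyrrole ring of the indole.

Assumption: 2 and a THF solution of 14 are purchased. Operations run in one flask, or telescoped without purification, count as one step.

**Step 1**
Reactants: 1 3,3-dimethoxyprop-1-ene (acrolein dimethyl acetal); 2 2-iodocyclopent-2-en-1-one
Product: 4 2-(3,3-dimethoxypropyl)cyclopent-2-en-1-one, via 9-(3,3-dimethoxypropyl)-9-BBN 3 (not isolated)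
Conditions: 1, 9-BBN-H, THF, 0 °C → rt; then 2, PdCl2(dppf) (5 mol %), AsPh3, Cs2CO3, DMF/THF/H2O, rt
Reagents that add atoms: none
Why: Anti-Markovnikov hydroboration followed by B-alkyl Suzuki–Miyaura coupling with an α-iodoenone installs the three carbons that later become CH2, C3 and C2 of the indole; no stereocentre is formed.

**Step 2**
Reactants: 4 2-(3,3-dimethoxypropyl)cyclopent-2-en-1-one
Product: 6 (2R,3R)-2-(3,3-dimethoxypropyl)-2,3-dimethylcyclopentan-1-one, via bromomagnesium enolate 5 (not isolated)
Conditions: MeMgBr, Cu(OTf)2 (3 mol %), chiral hydroxyalkyl-NHC precursor (4 mol %, antipode giving 3R), Et2O, −30 °C; then MeI (5 equiv), DMPU, −30 °C → rt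
Reagents that add atoms: methylmagnesium bromide C[Mg]Br; iodomethane CI
Why: Cu–NHC-catalysed enantioselective conjugate addition of a Grignard reagent to an α-substituted cyclopentenone sets C3 under catalyst control, and Mg enolate 5 is C-methylated anti to the new C3 methyl under substrate control, so the two methyls end trans and the acetal arm ends cis to the C3 methyl.

**Step 3**
Reactants: 6 (2R,3R)-2-(3,3-dimethoxypropyl)-2,3-dimethylcyclopentan-1-one; 7 dibromomethane; 8 methyl acrylate
Product: 13 methyl 3-[(1S,2R,3R)-2-(3,3-dimethoxypropyl)-2,3-dimethyl-6-oxocyclohexyl]propanoate, via dibromomethyl lithium alkoxide 9 (not isolated), via beta-oxido carbenoid 10 (not isolated), via ring-expanded lithium enolate 11 (not isolated), via lithium ester enolate 12 (not isolated)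
Conditions: 6 + 7, LiTMP, THF, −90 °C; n-BuLi, −90 → −10 °C; 8 (1.0 equiv, slow addition), −78 °C, 15 min; AcOH quench at −78 °C
Reagents that add atoms: none
Why: Proposed new method: LiCHBr2 adds to the ketone and Br/Li exchange gives β-oxido carbenoid 10, in which the alkoxide pushes the electron-rich, strain-relieving bond to the fully substituted carbon to displace bromide from the carbenoid carbon (1,2-shift with retention at the migrating quaternary stereocentre, ring expansion from five to six members); this gives only enolate 11 next to the quaternary centre, which no base could form from the ketone, and 11 adds to methyl acrylate axially, anti to the pseudo-axial acetal arm of the half-chair with C4-Me equatorial (the other half-chair would suffer a syn-axial Me/electrophile clash), which sets C1 of the ring as S; the closest known reaction type is the dibromomethyllithium (Nozaki–Yamamoto) ring enlargement of simple cycloalkanones with alkylative trapping of the derived enolates, which to my knowledge has not been shown with a migrating quaternary stereocentre or with Michael capture.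

**Step 4**
Reactants: 13 methyl 3-[(1S,2R,3R)-2-(3,3-dimethoxypropyl)-2,3-dimethyl-6-oxocyclohexyl]propanoate; 14 isopropenylmagnesium bromide
Product: 16 (4aS,5R,6R,8aR)-5-(3,3-dimethoxypropyl)-5,6-dimethyl-8a-(prop-1-en-2-yl)octahydro-2H-chromen-2-one, via bromomagnesium tertiary alkoxide 15 (not isolated)
Conditions: 14 (1.2 equiv), LaCl3·2LiCl (1 equiv), THF, −78 °C; warm to rt; H2O
Reagents that add atoms: none
Why: La(III)-assisted Grignard 1,2-addition suppresses enolisation and favours the ketone over the methyl ester at −78 °C, and it proceeds by equatorial attack on the chair with the ester arm equatorial because both axial trajectories are blocked by an axial C3 substituent, so the alkoxide sits cis to the arm and lactonises on warming; the new C8a centre (predicted R) is erased in step 5.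

**Step 5**
Reactants: 16 (4aS,5R,6R,8aR)-5-(3,3-dimethoxypropyl)-5,6-dimethyl-8a-(prop-1-en-2-yl)octahydro-2H-chromen-2-one
Product: 18 3-[(1S,2R,3R)-2-(3,3-dimethoxypropyl)-2,3-dimethyl-6-(propan-2-ylidene)cyclohexyl]propanoic acid, via phenylsilyl ester 17 (not isolated)
Conditions: Pd(PPh3)4 (5 mol %), PhSiH3 (2 equiv), THF, 45 °C; pH 5 phosphate buffer work-up
Reagents that add atoms: none
Why: In this Pd(0)-catalysed allylic hydrogenolysis (Tsuji–Trost ionisation with a silane as neutral hydride donor) the lactone carboxylate is the leaving group and C–H bond formation occurs at the unhindered CH2 terminus of the π-allyl, which leaves the tetrasubstituted isopropylidene and frees the acid in one operation without touching the acetal or any of the three stereocentres.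

**Step 6**
Reactants: 18 3-[(1S,2R,3R)-2-(3,3-dimethoxypropyl)-2,3-dimethyl-6-(propan-2-ylidene)cyclohexyl]propanoic acid; 19 2-iodoaniline
Product: 22 suaveolindole, via aldehyde acid 20 (not isolated), via N-(2-iodophenyl) enamine 21 (not isolated)
Conditions: PPTS (20 mol %), acetone/H2O 9:1, 40 °C, evaporate; then 19, Pd(OAc)2 (10 mol %), DABCO (4 equiv), DMF, 85 °C; acidify to pH 4–5
Reagents that add atoms: none
Why: Mild acetal hydrolysis is far faster than protonation of the tetrasubstituted alkene, and the Pd-catalysed o-iodoaniline/aldehyde annulation (enamine formation, oxidative addition, intramolecular Heck-type closure, aromatisation) builds the 3-substituted N–H indole under basic conditions, which avoids acid-induced alkene migration or lactonisation and touches no stereocentre.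

**Compound list**
1 | 3,3-dimethoxyprop-1-ene | C=CC(OC)OC | starting material
2 | 2-iodocyclopent-2-en-1-one | O=C1CCC=C1I | starting material
3 | 9-(3,3-dimethoxypropyl)-9-borabicyclo[3.3.1]nonane | COC(OC)CCCB1C2CCCC1CCC2 | intermediate (not isolated)
4 | 2-(3,3-dimethoxypropyl)cyclopent-2-en-1-one | COC(OC)CCC1=CCCC1=O | intermediate
5 | bromomagnesium (3R)-2-(3,3-dimethoxypropyl)-3-methylcyclopent-1-en-1-olate | C[C@@H]1CCC(O[Mg]Br)=C1CCC(OC)OC | intermediate (not isolated)
6 | (2R,3R)-2-(3,3-dimethoxypropyl)-2,3-dimethylcyclopentan-1-one | O=C1CC[C@@H](C)[C@@]1(C)CCC(OC)OC | intermediate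
7 | dibromomethane | BrCBr | starting material
8 | methyl acrylate | C=CC(=O)OC | starting material
9 | lithium (2R,3R)-1-(dibromomethyl)-2-(3,3-dimethoxypropyl)-2,3-dimethylcyclopentan-1-olate (C-1 epimers, inconsequential) | [Li]OC1(C(Br)Br)CC[C@@H](C)[C@@]1(C)CCC(OC)OC | intermediate (not isolated)
10 | lithium (2R,3R)-1-[bromo(lithio)methyl]-2-(3,3-dimethoxypropyl)-2,3-dimethylcyclopentan-1-olate (β-oxido carbenoid) | [Li]OC1(C([Li])Br)CC[C@@H](C)[C@@]1(C)CCC(OC)OC | intermediate (not isolated)
11 | lithium (3R,4R)-3-(3,3-dimethoxypropyl)-3,4-dimethylcyclohex-1-en-1-olate | [Li]OC1=C[C@](C)(CCC(OC)OC)[C@H](C)CC1 | intermediate (not isolated)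
12 | lithium ester enolate of 13 | O=C1CC[C@@H](C)[C@@](C)(CCC(OC)OC)[C@@H]1CC=C(OC)O[Li] | intermediate (not isolated)
13 | methyl 3-[(1S,2R,3R)-2-(3,3-dimethoxypropyl)-2,3-dimethyl-6-oxocyclohexyl]propanoate | O=C1CC[C@@H](C)[C@@](C)(CCC(OC)OC)[C@@H]1CCC(=O)OC | intermediate
14 | isopropenylmagnesium bromide | C=C(C)[Mg]Br | starting material
15 | bromomagnesium alkoxide of methyl 3-[2-(3,3-dimethoxypropyl)-6-hydroxy-2,3-dimethyl-6-(prop-1-en-2-yl)cyclohexyl]propanoate (O cis to the ester arm) | C=C(C)[C@@]1(O[Mg]Br)CC[C@@H](C)[C@@](C)(CCC(OC)OC)[C@@H]1CCC(=O)OC | intermediate (not isolated)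
16 | (4aS,5R,6R,8aR)-5-(3,3-dimethoxypropyl)-5,6-dimethyl-8a-(prop-1-en-2-yl)octahydro-2H-chromen-2-one | C=C(C)[C@@]12CC[C@@H](C)[C@@](C)(CCC(OC)OC)[C@@H]1CCC(=O)O2 | intermediate
17 | phenylsilyl ester of 18 | CC(C)=C1CC[C@@H](C)[C@@](C)(CCC(OC)OC)[C@@H]1CCC(=O)O[SiH2]c1ccccc1 | intermediate (not isolated)
18 | 3-[(1S,2R,3R)-2-(3,3-dimethoxypropyl)-2,3-dimethyl-6-(propan-2-ylidene)cyclohexyl]propanoic acid | CC(C)=C1CC[C@@H](C)[C@@](C)(CCC(OC)OC)[C@@H]1CCC(=O)O | intermediate
19 | 2-iodoaniline | Nc1ccccc1I | starting material
20 | 3-[(1S,2R,3R)-2,3-dimethyl-2-(3-oxopropyl)-6-(propan-2-ylidene)cyclohexyl]propanoic acid | CC(C)=C1CC[C@@H](C)[C@@](C)(CCC=O)[C@@H]1CCC(=O)O | intermediate (not isolated)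
21 | N-(2-iodophenyl) enamine of 20 | CC(C)=C1CC[C@@H](C)[C@@](C)(C/C=C/Nc2ccccc2I)[C@@H]1CCC(=O)O | intermediate (not isolated)
22 | suaveolindole, 3-[(1S,2R,3R)-2-(1H-indol-3-ylmethyl)-2,3-dimethyl-6-(propan-2-ylidene)cyclohexyl]propanoic acid | CC(C)=C1CC[C@@H](C)[C@@](C)(Cc2c[nH]c3ccccc23)[C@@H]1CCC(=O)O | target

**Total step count:** 6. **Longest linear sequence:** 6 (steps 1–6).

**Steps most likely to fail**

Step 3 (the proposed new step). The risks are migration of the CH2 carbon instead of the quaternary carbon, enolisation of 6 by the amide or carbenoid base, and oligomerisation of acrylate by ester enolate 12.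

The fallback uses known chemistry, sets out from 6 and returns at enolate 11, and from there to 13.
- Bis(phenylthio)methyllithium is added to 6 in THF (−78 → 0 °C). This gives (2R,3R)-1-[bis(phenylsulfanyl)methyl]-2-(3,3-dimethoxypropyl)-2,3-dimethylcyclopentan-1-ol F1.
- CuOTf and i-Pr2NEt in benzene at 45 °C abstract one thiolate. This triggers the established thionium-type semipinacol ring expansion, in which the more substituted carbon migrates. The product is (3R,4R)-3-(3,3-dimethoxypropyl)-3,4-dimethyl-2-(phenylsulfanyl)cyclohexan-1-one F2.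
- Reductive C–S cleavage with 2 equiv lithium naphthalenide (THF, −78 °C) regenerates exactly enolate 11, free of amine and butyl bromide.
- 11 is then treated with 8 as in step 3.

Step 5. The risks are hydride delivery to the ring terminus, which gives the isopropenyl isomer, and β-hydride elimination to a diene.

The fallback sets out from 16 and returns at 18.
- The other regiochemistry is accepted on purpose. Formate hydrogenolysis (Pd(OAc)2, PBu3, HCO2H/Et3N, THF) reliably places H on the substituted terminus. It gives 3-[(1R,2R,3R)-2-(3,3-dimethoxypropyl)-2,3-dimethyl-6-(prop-1-en-2-yl)cyclohexyl]propanoic acid F5; the C-6 configuration is irrelevant.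
- A cobalt(salen)/PhSiH3 hydrogen-atom-transfer alkene isomerisation (benzene, rt) then moves the 1,1-disubstituted alkene into the tetrasubstituted position to give 18.

Step 4. The risks are enolisation or epimerisation at the α-centre, competing attack on the ester, and formation of the alkoxide trans to the arm, which cannot lactonise.

The fallback sets out from 13, bypasses 16 and returns at 18.
- The lithium enolate of S-phenyl 2-methylpropanethioate (LDA, THF, −78 → 0 °C) adds to the ketone and closes to a spiro-β-lactone. This is methyl 3-[(5S,6R,7R)-6-(3,3-dimethoxypropyl)-3,3,6,7-tetramethyl-2-oxo-1-oxaspiro[3.5]nonan-5-yl]propanoate F3.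
- Thermal decarboxylation (toluene, silica gel, 110 °C) gives methyl 3-[(1S,2R,3R)-2-(3,3-dimethoxypropyl)-2,3-dimethyl-6-(propan-2-ylidene)cyclohexyl]propanoate F4.
- LiOH in THF/H2O hydrolyses F4 to 18.

**Further compounds**
F1 | step 3 | (2R,3R)-1-[bis(phenylsulfanyl)methyl]-2-(3,3-dimethoxypropyl)-2,3-dimethylcyclopentan-1-ol | OC1(C(Sc2ccccc2)Sc2ccccc2)CC[C@@H](C)[C@@]1(C)CCC(OC)OC
F2 | step 3 | (3R,4R)-3-(3,3-dimethoxypropyl)-3,4-dimethyl-2-(phenylsulfanyl)cyclohexan-1-one | O=C1CC[C@@H](C)[C@@](C)(CCC(OC)OC)C1Sc1ccccc1
F3 | step 4 | methyl 3-[(5S,6R,7R)-6-(3,3-dimethoxypropyl)-3,3,6,7-tetramethyl-2-oxo-1-oxaspiro[3.5]nonan-5-yl]propanoate | CC1(C)C(=O)OC12CC[C@@H](C)[C@@](C)(CCC(OC)OC)[C@@H]2CCC(=O)OC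
F4 | step 4 | methyl 3-[(1S,2R,3R)-2-(3,3-dimethoxypropyl)-2,3-dimethyl-6-(propan-2-ylidene)cyclohexyl]propanoate | CC(C)=C1CC[C@@H](C)[C@@](C)(CCC(OC)OC)[C@@H]1CCC(=O)OC
F5 | step 5 | 3-[(1R,2R,3R)-2-(3,3-dimethoxypropyl)-2,3-dimethyl-6-(prop-1-en-2-yl)cyclohexyl]propanoic acid | C=C(C)C1CC[C@@H](C)[C@@](C)(CCC(OC)OC)[C@@H]1CCC(=O)O
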